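The time of the run, 12 h, drops out of the one quantity I carry through this flask.

substrate 0.57 M; gas phase 84 mM (held); catalyst 5.7 mM; time 12 h

    gas phase ⇌ dissolved gas, rate k1*(csat - [dissolved gas]) (k1 = 0.031 min⁻¹, csat = 84 mM)
    substrate + dissolved gas + catalyst → catalyst + target (k2 = 3.0 M⁻² min⁻¹)
    substrate + target → side product (k3 = 4.1 × 10⁻⁴ M⁻¹ min⁻¹)
    crystals ⇌ target, rate k4*(cs4 - [target]) while solid is left; crystals form when [target] > cs4 (cs4 = 0.098 M, k4 = 0.68 min⁻¹)
    substrate + dissolved gas → uncatalysed product (k5 = 0.019 M⁻¹ min⁻¹)

1. amount of target and crystals together at 12 h, in percent of the substrate charged
2. the change that raises the amount of target and crystals together at 12 h, in percent of the substrate charged most ("none" if none brings more than 2 percentage points) (Monday's / Friday's / Saturday's / Wednesday's / none)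
3. amount of target and crystals together at 12 h, in percent of the substrate charged, after Monday's

- Monday's: doubling the amount of catalyst, all else as stated
- Friday's: doubling the saturation concentration of gas phase, all else as stated
- Saturday's: doubling the solubility in step 4, all else as stated
- Wednesday's: doubling the transfer coefficient of step 1, all else as stated

- a species is counted by the substrate in it: one side product counts as two
- amounts and yields of target count crystals too
- given per volume of solution although it is solid: crystals
- at the start none of the gas is dissolved
- run time (flask): 12 h

Steps 2 and 5 both run on substrate times dissolved gas, so in their quotient these and time cancel. The catalyst comes back unchanged from step 2. I therefore carry the branch share, the fraction of the substrate consumed by steps 2 and 5 together that step 2 takes, a selectivity: 47.4%. The reading to watch is target over target plus uncatalysed product.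

Next I need the fraction of substrate left. Step 1 at full drive would deliver the charge in 3.65 h, and the two branches with saturated solution have a time constant of 5.50 h. Balancing delivery against consumption with the substrate as charged puts dissolved gas at 60.1% of saturation. Held there, the decay is pseudo-first-order and leaves 26.9% of the substrate, so my first figure for target is 34.6%.

The weak link is that held gas level: the same balance puts dissolved gas higher as substrate falls. Integrating the moving balance gives: time equals the first constant times (1 − fraction left) plus the second times ln(1/fraction left). Two rounds of substitution give 19.4% left, so I commit to 38.2%. I neglect step 3, under which dissolved target has a half-life of 49 h, longer than the run.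

Monday's raises the share to 64.3%. With the second constant at 3.73 h the same substitution gives 58.0% target. Friday's and Wednesday's leave the share unchanged, and even full conversion at that share gives less than Monday's figure. Saturday's acts through dissolved target and step 3, whose half-life is longer than the run, so I expect little from it.

The forecast says “Dissolved gas is transfer-limited and split between the catalysed and uncatalysed routes”. It gives 36.2% (34% to 38.5%), names Monday's, and gives 56.2% (53% to 59%) after that change. My figures stand higher than its central values.

The simulation gives 36.2% and, after Monday's, 55.8%. The gains are 20 percentage points for Monday's, 8.8 points for Friday's, 2.5 points for Wednesday's and −0.42 points for Saturday's. At 12.0 h this flask holds 36.2% target, crystals counted, and 41.4% uncatalysed product, so target is 46.6% of the two, beside the share of 47.4%. The neighbouring flask with 0.023 M of catalyst has a share of 78.4%. At 12.0 h it holds 74.7% target, crystals counted, and 20.8% uncatalysed product, so target is 78.2% of the two.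

The numbers stand for no real mixture; the flask was simulated.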